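## Retrosynthetic overview

- Both rings close in the last step. An α-hydroxyallyl radical at C6, made by photocatalytic hydrogen-atom transfer from an acyclic primary allylic alcohol, adds to C7 of a 2-(acetoxymethyl)enoate to close the ten-membered carbocycle first. Loss of acetate then unveils the exo-methylene, and the C6–OH lactonises to give the γ-lactone second.
- The 1-OH/3-OAc anti-diol comes from a boron aldol (C2–C3) of a methyl ketone with a Z-enal, followed by Evans–Tishchenko reduction with acetaldehyde.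
- Ketone/acceptor arm (C1, C2, C7–C14): (Z)-3-methylpent-2-en-4-yn-1-ol → enal → vinyl addition and lipase resolution (C8) → angelate → alkyne hydration → cross-metathesis with methyl 2-(acetoxymethyl)acrylate.
- Enal arm (C3–C6, C15): but-2-yn-1-ol → Z-vinyl iodide → silyl ether → formylation.

Assumption: the structure is taken exactly as drawn, that is (1S,3S,6R,7R,8R) in germacrane numbering with a cis-fused 12,6-lactone, 4Z and 9Z ring alkenes and a Z (angelate) ester; germacrane locants C1–C15 are used throughout.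

## Route

Step 1
Reactants: 1 (Z)-3-methylpent-2-en-4-yn-1-ol
Product: 2 (Z)-3-methylpent-2-en-4-ynal
Conditions: MnO2 (15 equiv), CH2Cl2, rt
Reagents that add atoms: none
Why: Allylic oxidation with activated MnO2 stops at the enal (C8) and leaves the alkyne and the Z-alkene (future C9=C10) untouched.

Step 2
Reactants: 2 (Z)-3-methylpent-2-en-4-ynal
Product: 3 rac-(4Z)-5-methylhepta-1,4-dien-6-yn-3-ol
Conditions: CH2=CHMgBr (1.1 equiv), THF, −78 °C; aq. NH4Cl
Reagents that add atoms: vinylmagnesium bromide, C=C[Mg]Br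
Why: Grignard 1,2-addition to the aldehyde at low temperature outruns acetylide formation and conjugate addition and gives the bis-allylic carbinol (C8, with C7 attached) as a racemate.

Step 3
Reactants: 3 rac-(4Z)-5-methylhepta-1,4-dien-6-yn-3-ol
Product: 4 (3S,4Z)-5-methylhepta-1,4-dien-6-yn-3-ol
Conditions: immobilised Candida antarctica lipase B (Novozym 435), vinyl acetate, MTBE, 30 °C, to about 52% conversion; chromatography
Reagents that add atoms: none
Why: Enzymatic kinetic resolution by transesterification: by Kazlauskas' rule (vinyl as medium, branched enynyl as large group) the 3R alcohol is acetylated and the 3S alcohol, whose carbinol carbon becomes C8, is recovered.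

Step 4
Reactants: 4 (3S,4Z)-5-methylhepta-1,4-dien-6-yn-3-ol; 5 angelic acid
Product: 7 (3S,4Z)-5-methylhepta-1,4-dien-6-yn-3-yl (2Z)-2-methylbut-2-enoate, via angelic 2,4,6-trichlorobenzoic anhydride 6 (not isolated)
Conditions: 5, 2,4,6-trichlorobenzoyl chloride, Et3N, toluene, rt; then 4, toluene, 80 °C (no DMAP)
Reagents that add atoms: none
Why: Yamaguchi-type esterification through the mixed anhydride without a nucleophilic catalyst acylates O8 with retention at C8 and without angelate-to-tiglate isomerisation.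

Step 5
Reactants: 7 (3S,4Z)-5-methylhepta-1,4-dien-6-yn-3-yl (2Z)-2-methylbut-2-enoate
Product: 8 (3S,4Z)-5-methyl-6-oxohepta-1,4-dien-3-yl (2Z)-2-methylbut-2-enoate
Conditions: Ph3PAuNTf2 (2 mol%), 1,4-dioxane/H2O (10:1), 40 °C
Reagents that add atoms: water, O
Why: Gold-catalysed Markovnikov hydration of the terminal alkyne gives the methyl ketone (C1=O, C2H3), and it is done only after O8 is acylated so that the Z-γ-oxygenated enone cannot close to a hemiketal and dehydrate to a furan.

Step 6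
Reactants: 9 methyl 2-(hydroxymethyl)prop-2-enoate
Product: 10 methyl 2-(acetoxymethyl)prop-2-enoate
Conditions: Ac2O, pyridine, CH2Cl2, 0 °C to rt
Reagents that add atoms: acetic anhydride, CC(=O)OC(C)=O
Why: Simple O-acetylation turns the primary allylic hydroxyl (on the future C13) into the leaving group that later unveils the exo-methylene.

Step 7
Reactants: 8 (3S,4Z)-5-methyl-6-oxohepta-1,4-dien-3-yl (2Z)-2-methylbut-2-enoate; 10 methyl 2-(acetoxymethyl)prop-2-enoate
Product: 11 methyl (2E,4R,5Z)-2-(acetoxymethyl)-6-methyl-4-{[(2Z)-2-methylbut-2-enoyl]oxy}-7-oxoocta-2,5-dienoate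
Conditions: 10 (4 equiv), second-generation Hoveyda–Grubbs catalyst RuCl2(H2IMes)(=CH-C6H4-2-OiPr) (10 mol%), CH2Cl2, 40 °C
Reagents that add atoms: none
Why: Olefin cross-metathesis of the monosubstituted vinyl group with the 1,1-disubstituted acrylate (in excess) forms C7=C11 as the thermodynamically favoured 2E enoate, while the trisubstituted and conjugated alkenes and the C8 stereocentre are inert (the descriptor changes from S to R only through priorities).

Step 8
Reactants: 12 but-2-yn-1-ol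
Product: 14 (Z)-3-iodobut-2-en-1-ol, via cyclic sodium alkenylaluminate 13 (not isolated)
Conditions: NaAlH2(OCH2CH2OCH3)2, THF, 0 °C to rt; then I2, −78 to 0 °C
Reagents that add atoms: iodine, II
Why: Hydroxyl-directed trans-hydroalumination places aluminium on the distal carbon cis to CH2O, and iodinolysis with retention gives only the Z-vinyl iodide (future Z-C4=C5).

Step 9
Reactants: 14 (Z)-3-iodobut-2-en-1-ol
Product: 15 (Z)-tert-butyl[(3-iodobut-2-en-1-yl)oxy]dimethylsilane
Conditions: TBSCl, imidazole, CH2Cl2, 0 °C to rt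
Reagents that add atoms: tert-butyldimethylsilyl chloride, CC(C)(C)[Si](C)(C)Cl
Why: Standard silylation protects the primary alcohol (future C6–OH) for the organolithium step.

Step 10
Reactants: 15 (Z)-tert-butyl[(3-iodobut-2-en-1-yl)oxy]dimethylsilane
Product: 17 (2Z)-4-[(tert-butyldimethylsilyl)oxy]-2-methylbut-2-enal, via Z-alkenyllithium 16 (not isolated)
Conditions: t-BuLi (2.1 equiv), Et2O, −78 °C; DMF, −78 to 0 °C; aq. NH4Cl
Reagents that add atoms: N,N-dimethylformamide, CN(C)C=O
Why: Iodine–lithium exchange and formylation both proceed with retention of alkene geometry, giving the Z-enal whose carbonyl carbon is C3.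

Step 11
Reactants: 11 methyl (2E,4R,5Z)-2-(acetoxymethyl)-6-methyl-4-{[(2Z)-2-methylbut-2-enoyl]oxy}-7-oxoocta-2,5-dienoate; 17 (2Z)-4-[(tert-butyldimethylsilyl)oxy]-2-methylbut-2-enal
Product: 19 methyl (2E,4R,5Z,9S,10Z)-2-(acetoxymethyl)-12-[(tert-butyldimethylsilyl)oxy]-9-hydroxy-6,10-dimethyl-4-{[(2Z)-2-methylbut-2-enoyl]oxy}-7-oxododeca-2,5,10-trienoate, via diisopinocampheylboron enolate 18 (not isolated)
Conditions: (+)-Ipc2BCl, Et3N, Et2O, 0 °C; then 17, −78 to −20 °C; H2O2, pH 7 buffer, MeOH, 0 °C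
Reagents that add atoms: none
Why: Paterson boron aldol: the ketone is enolised regioselectively on the methyl side (C2) and the chiral enolate adds to the si face of the enal through a closed boat-like transition state (reagent control; methyl ketones show the opposite aldehyde-face sense to ethyl ketones, hence the (+)-reagent), setting C3 as S, with the minor diastereomer removed by chromatography.

Step 12
Reactants: 19 methyl (2E,4R,5Z,9S,10Z)-2-(acetoxymethyl)-12-[(tert-butyldimethylsilyl)oxy]-9-hydroxy-6,10-dimethyl-4-{[(2Z)-2-methylbut-2-enoyl]oxy}-7-oxododeca-2,5,10-trienoate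
Product: 20 methyl (2E,4R,5Z,7S,9S,10Z)-9-acetoxy-2-(acetoxymethyl)-12-[(tert-butyldimethylsilyl)oxy]-7-hydroxy-6,10-dimethyl-4-{[(2Z)-2-methylbut-2-enoyl]oxy}dodeca-2,5,10-trienoate
Conditions: CH3CHO (10 equiv), SmI2 (0.3 equiv), THF, −10 °C
Reagents that add atoms: acetaldehyde, CC=O
Why: Evans–Tishchenko reduction: the samarium-bound hemiacetal of the C3–OH with acetaldehyde delivers hydride intramolecularly to the C1 ketone through a chair-like bicyclic transition state, giving the 1,3-anti diol (1S) with the acetate on O3 and O1 free, which is exactly the pattern of the target.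

Step 13
Reactants: 20 methyl (2E,4R,5Z,7S,9S,10Z)-9-acetoxy-2-(acetoxymethyl)-12-[(tert-butyldimethylsilyl)oxy]-7-hydroxy-6,10-dimethyl-4-{[(2Z)-2-methylbut-2-enoyl]oxy}dodeca-2,5,10-trienoate
Product: 21 methyl (2E,4R,5Z,7S,9S,10Z)-9-acetoxy-2-(acetoxymethyl)-7,12-dihydroxy-6,10-dimethyl-4-{[(2Z)-2-methylbut-2-enoyl]oxy}dodeca-2,5,10-trienoate
Conditions: HF·pyridine, pyridine, THF, 0 °C
Reagents that add atoms: none
Why: Buffered fluoride cleaves the only silyl ether without acyl migration or ester cleavage, unmasking the primary allylic alcohol whose α-C–H bond is used next.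

Step 14
Reactants: 21 methyl (2E,4R,5Z,7S,9S,10Z)-9-acetoxy-2-(acetoxymethyl)-7,12-dihydroxy-6,10-dimethyl-4-{[(2Z)-2-methylbut-2-enoyl]oxy}dodeca-2,5,10-trienoate
Product: 24 (3aR,4R,5Z,7S,9S,10Z,11aR)-9-acetoxy-7-hydroxy-6,10-dimethyl-3-methylidene-2-oxo-2,3,3a,4,7,8,9,11a-octahydrocyclodeca[b]furan-4-yl (2Z)-2-methylbut-2-enoate, via C6 α-hydroxyallyl radical 22 (not isolated), via macrocyclic hydroxy ester 23 (not isolated)
Conditions: Ir[dF(CF3)ppy]2(dtbbpy)PF6 (2 mol%), quinuclidine (20 mol%), Bu4N(H2PO4) (25 mol%), MeCN (0.003 M), 450 nm LEDs, −20 °C; then PPTS (cat.), CH2Cl2, rt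
Reagents that add atoms: none
Why: Proposed new method: the excited iridium photocatalyst oxidises quinuclidine to its radical cation, which abstracts the hydridic, phosphate-hydrogen-bond-activated allylic α-C–H of the primary alcohol (C6) in preference to α-acyloxy and simple allylic C–H bonds; the neutral α-hydroxyallyl radical (slow to rotate at −20 °C, and with no strong reductant present that could expel the C3 or C8 acyloxy groups) adds through C6 to C7 of the tethered enoate in a ten-membered Giese ring closure, anti to the C8 acyloxy group in the A(1,3)-minimised Felkin–Anh conformer (sets 7R) and with O6–H hydrogen-bonded to the ester carbonyl so that C5 and C8 end up cis (sets 6R); the α-ester radical is then reduced by the divalent iridium species to the enolate, which expels acetate (E1cB) to form the exo-methylene, and the cis hydroxy ester lactonises; closest known reaction type: photoredox/quinuclidine hydrogen-atom-transfer α-C–H alkylation of alcohols with acrylates to γ-lactones, combined with radical addition–elimination on 2-(acyloxymethyl)acrylates and macrocyclic Giese cyclisation.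

## Compound list

1 | (Z)-3-methylpent-2-en-4-yn-1-ol | C#C/C(C)=C\CO | starting material
2 | (Z)-3-methylpent-2-en-4-ynal | C#C/C(C)=C\C=O | intermediate
3 | rac-(4Z)-5-methylhepta-1,4-dien-6-yn-3-ol | C#C/C(C)=C\C(O)C=C | intermediate
4 | (3S,4Z)-5-methylhepta-1,4-dien-6-yn-3-ol | C#C/C(C)=C\[C@@H](O)C=C | intermediate
5 | angelic acid, (2Z)-2-methylbut-2-enoic acid | C/C=C(/C)C(=O)O | starting material
6 | (2Z)-2-methylbut-2-enoic 2,4,6-trichlorobenzoic anhydride | C/C=C(/C)C(=O)OC(=O)c1c(Cl)cc(Cl)cc1Cl | intermediate (not isolated)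
7 | (3S,4Z)-5-methylhepta-1,4-dien-6-yn-3-yl (2Z)-2-methylbut-2-enoate | C#C/C(C)=C\[C@@H](OC(=O)/C(C)=C\C)C=C | intermediate
8 | (3S,4Z)-5-methyl-6-oxohepta-1,4-dien-3-yl (2Z)-2-methylbut-2-enoate | CC(=O)/C(C)=C\[C@@H](OC(=O)/C(C)=C\C)C=C | intermediate
9 | methyl 2-(hydroxymethyl)prop-2-enoate | C=C(CO)C(=O)OC | starting material
10 | methyl 2-(acetoxymethyl)prop-2-enoate | C=C(COC(C)=O)C(=O)OC | intermediate
11 | methyl (2E,4R,5Z)-2-(acetoxymethyl)-6-methyl-4-{[(2Z)-2-methylbut-2-enoyl]oxy}-7-oxoocta-2,5-dienoate | CC(=O)/C(C)=C\[C@@H](OC(=O)/C(C)=C\C)/C=C(/C(=O)OC)COC(C)=O | intermediate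
12 | but-2-yn-1-ol | CC#CCO | starting material
13 | cyclic sodium alkenylaluminate (Al bound to O and to C3 of the butenyl unit, two 2-methoxyethoxy ligands) | CC1=CCO[Al-]1(OCCOC)OCCOC.[Na+] | intermediate (not isolated)
14 | (Z)-3-iodobut-2-en-1-ol | C/C(I)=C/CO | intermediate
15 | (Z)-tert-butyl[(3-iodobut-2-en-1-yl)oxy]dimethylsilane | C/C(I)=C/CO[Si](C)(C)C(C)(C)C | intermediate
16 | (E)-[4-(tert-butyldimethylsilyloxy)but-2-en-2-yl]lithium | C/C([Li])=C/CO[Si](C)(C)C(C)(C)C | intermediate (not isolated)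
17 | (2Z)-4-[(tert-butyldimethylsilyl)oxy]-2-methylbut-2-enal | O=C/C(C)=C\CO[Si](C)(C)C(C)(C)C | intermediate
18 | (+)-diisopinocampheylboron enolate of 11 (O–B on C1, C2 as CH2=; Ipc groups from (−)-α-pinene) | C=C(OB([C@H]1C[C@H]2C[C@@H]([C@@H]1C)C2(C)C)[C@H]1C[C@H]2C[C@@H]([C@@H]1C)C2(C)C)/C(C)=C\[C@@H](OC(=O)/C(C)=C\C)/C=C(/C(=O)OC)COC(C)=O | intermediate (not isolated)
19 | methyl (2E,4R,5Z,9S,10Z)-2-(acetoxymethyl)-12-[(tert-butyldimethylsilyl)oxy]-9-hydroxy-6,10-dimethyl-4-{[(2Z)-2-methylbut-2-enoyl]oxy}-7-oxododeca-2,5,10-trienoate | CC(C)(C)[Si](C)(C)OC/C=C(/C)[C@@H](O)CC(=O)/C(C)=C\[C@@H](OC(=O)/C(C)=C\C)/C=C(/C(=O)OC)COC(C)=O | intermediate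
20 | methyl (2E,4R,5Z,7S,9S,10Z)-9-acetoxy-2-(acetoxymethyl)-12-[(tert-butyldimethylsilyl)oxy]-7-hydroxy-6,10-dimethyl-4-{[(2Z)-2-methylbut-2-enoyl]oxy}dodeca-2,5,10-trienoate | CC(C)(C)[Si](C)(C)OC/C=C(/C)[C@@H](OC(C)=O)C[C@H](O)/C(C)=C\[C@@H](OC(=O)/C(C)=C\C)/C=C(/C(=O)OC)COC(C)=O | intermediate
21 | methyl (2E,4R,5Z,7S,9S,10Z)-9-acetoxy-2-(acetoxymethyl)-7,12-dihydroxy-6,10-dimethyl-4-{[(2Z)-2-methylbut-2-enoyl]oxy}dodeca-2,5,10-trienoate | OC/C=C(/C)[C@@H](OC(C)=O)C[C@H](O)/C(C)=C\[C@@H](OC(=O)/C(C)=C\C)/C=C(/C(=O)OC)COC(C)=O | intermediate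
22 | C6-centred α-hydroxyallyl radical of 21 | O[CH]/C=C(/C)[C@@H](OC(C)=O)C[C@H](O)/C(C)=C\[C@@H](OC(=O)/C(C)=C\C)/C=C(/C(=O)OC)COC(C)=O | intermediate (not isolated)
23 | methyl 2-[(1R,2R,3Z,5S,7S,8Z,10R)-5-acetoxy-2,7-dihydroxy-4,8-dimethyl-10-{[(2Z)-2-methylbut-2-enoyl]oxy}cyclodeca-3,8-dien-1-yl]prop-2-enoate | C=C(C(=O)OC)[C@@H]1[C@H](O)/C=C(/C)[C@@H](OC(C)=O)C[C@H](O)/C(C)=C\[C@H]1OC(=O)/C(C)=C\C | intermediate (not isolated)
24 | (3aR,4R,5Z,7S,9S,10Z,11aR)-9-acetoxy-7-hydroxy-6,10-dimethyl-3-methylidene-2-oxo-2,3,3a,4,7,8,9,11a-octahydrocyclodeca[b]furan-4-yl (2Z)-2-methylbut-2-enoate | C=C1C(=O)O[C@@H]2/C=C(/C)[C@@H](OC(C)=O)C[C@H](O)/C(C)=C\[C@@H](OC(=O)/C(C)=C\C)[C@H]12 | target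

## Step count and risks

Total step count: 14. Longest linear sequence: 10 steps (1, 2, 3, 4, 5, 7, 11, 12, 13, 14).

The three steps most likely to fail:

**Step 14 (radical macrocyclisation/lactonisation).** Likely failure modes are parasitic hydrogen abstraction at C1–H, slow ten-membered closure of a stabilised allyl radical with dimerisation or Z/E scrambling, and the wrong C6 epimer. The fallback sets out from 21 and returns at 24. TEMPO/PhI(OAc)2 in CH2Cl2 oxidises the primary allylic alcohol selectively to the Z-enal F1. A palladium/indium umpolung allylation (Pd(PPh3)4 catalyst, InI, THF/HMPA, high dilution) then ionises the 2-(acetoxymethyl)enoate with zerovalent palladium and transmetallates to the allylindium intermediate F2. This adds through C7 to the C6 aldehyde in a closed chair transition state (syn adduct, that is the cis-lactone) and lactonises to 24.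

**Step 7 (cross-metathesis).** The hindered allylic ester and the 1,1-disubstituted acrylate may react too slowly or give homodimers. The fallback sets out from 8 and returns at 11. Lemieux–Johnson cleavage of the terminal vinyl group (OsO4 catalyst, NaIO4, 2,6-lutidine, dioxane/H2O) gives the α-acyloxy aldehyde F3. Morita–Baylis–Hillman reaction with methyl acrylate (DABCO) gives the adduct F4, and acetylation (Ac2O, pyridine) gives the acetate F5. DABCO-catalysed allylic transposition (SN2′–SN2′) then delivers the thermodynamic 2E 2-(acetoxymethyl)enoate 11.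

**Step 11 (boron aldol).** Enolisation of 11 may be compromised by the base-sensitive allylic acetate and the acidic C8–H, and facial selectivity with a methyl ketone is only moderate. The fallback sets out from 8 and 17 and returns at 20, postponing the metathesis. The same (+)-Ipc2BCl aldol on the simpler vinyl ketone 8 gives the β-hydroxy ketone F6, where diastereomers are easier to separate. Evans–Tishchenko reduction (CH3CHO, SmI2 catalyst) gives the anti-diol monoacetate F7, and cross-metathesis of F7 with 10 under the conditions of step 7 gives 20.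

## Further compounds

F1 | step 14 | methyl (2E,4R,5Z,7S,9S,10Z)-9-acetoxy-2-(acetoxymethyl)-7-hydroxy-6,10-dimethyl-4-{[(2Z)-2-methylbut-2-enoyl]oxy}-12-oxododeca-2,5,10-trienoate | O=C/C=C(/C)[C@@H](OC(C)=O)C[C@H](O)/C(C)=C\[C@@H](OC(=O)/C(C)=C\C)/C=C(/C(=O)OC)COC(C)=O
F2 | step 14 | allylindium intermediate from F1 (C13 acetoxy replaced by acetato(iodo)indium) | O=C/C=C(/C)[C@@H](OC(C)=O)C[C@H](O)/C(C)=C\[C@@H](OC(=O)/C(C)=C\C)/C=C(/C(=O)OC)C[In](I)OC(C)=O
F3 | step 7 | (2R,3Z)-4-methyl-1,5-dioxohex-3-en-2-yl (2Z)-2-methylbut-2-enoate | CC(=O)/C(C)=C\[C@@H](OC(=O)/C(C)=C\C)C=O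
F4 | step 7 | methyl (4R,5Z)-3-hydroxy-6-methyl-2-methylidene-4-{[(2Z)-2-methylbut-2-enoyl]oxy}-7-oxooct-5-enoate (C3 epimers) | CC(=O)/C(C)=C\[C@@H](OC(=O)/C(C)=C\C)C(O)C(=C)C(=O)OC
F5 | step 7 | methyl (4R,5Z)-3-acetoxy-6-methyl-2-methylidene-4-{[(2Z)-2-methylbut-2-enoyl]oxy}-7-oxooct-5-enoate (C3 epimers) | CC(=O)/C(C)=C\[C@@H](OC(=O)/C(C)=C\C)C(OC(C)=O)C(=C)C(=O)OC
F6 | step 11 | (3S,4Z,8S,9Z)-11-[(tert-butyldimethylsilyl)oxy]-8-hydroxy-5,9-dimethyl-6-oxoundeca-1,4,9-trien-3-yl (2Z)-2-methylbut-2-enoate | CC(C)(C)[Si](C)(C)OC/C=C(/C)[C@@H](O)CC(=O)/C(C)=C\[C@@H](OC(=O)/C(C)=C\C)C=C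
F7 | step 11 | (3S,4Z,6S,8S,9Z)-8-acetoxy-11-[(tert-butyldimethylsilyl)oxy]-6-hydroxy-5,9-dimethylundeca-1,4,9-trien-3-yl (2Z)-2-methylbut-2-enoate | CC(C)(C)[Si](C)(C)OC/C=C(/C)[C@@H](OC(C)=O)C[C@H](O)/C(C)=C\[C@@H](OC(=O)/C(C)=C\C)C=C
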